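Readings and results were generated by integration from invented constants, and the scatter is random.

Start from the starting material left in the cedar run at its last reading, 64% at 30.0 min, set the 28% of target beside it, and note that the two fall short of the charge by a gap of 8 percentage points, which no peak shows.

in all of them: free catalyst 10 mol%
- larch: starting material 2 M; partner 0.47 equiv; temperature 75 °C; run made earlier
- cedar: starting material 2 M; partner 0.91 equiv; temperature 90 °C; run made earlier
- summer: starting material 2.0 M; partner 0.400 equiv; temperature 90 °C; time 40 min
- autumn: starting material 2.0 M; partner 0.800 equiv; temperature 90 °C; time 40 min

| run | time / min | target / % | starting material / % |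
|---|---|---|---|
| larch | 4.00 | 2 | 96 |
| larch | 10.0 | 0 | 92 |
| larch | 20.0 | 6 | 90 |
| larch | 30.0 | 4 | 90 |
| larch | 40.0 | 4 | 83 |
| larch | 60.0 | 13 | 78 |
| cedar | 2.50 | 4 | 91 |
| cedar | 4.00 | 5 | 90 |
| cedar | 6.00 | 6 | 87 |
| cedar | 10.0 | 7 | 85 |
| cedar | 15.0 | 15 | 78 |
| cedar | 30.0 | 28 | 64 |

(readings scatter by 2 percentage points)

* the winner by amount of target, in percent of the starting material charged; "neither" if no more than 2 percentage points parts them (summer / autumn / neither)
* how much target is there at the end, in percent of the starting material charged: summer
* how much target is there at the end, in percent of the starting material charged: autumn

- the numbers in the tables scatter by 2 percentage points (one standard deviation)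

Divide the target gained by the starting material lost between cedar's readings at 10.0 min and 30.0 min, so that time drops out, and get 1.00: within the scatter, the gap reads the same at both ends of that stretch while starting material turns into target. Divide the gap by the catalyst charge and call the result the held share h, 0.800, a reading with the scatter of two peaks.

Now climb the ladder of times in cedar. The lowest rung is the gap itself, already 5 points at 2.50 min. Next, take the pace of target between cedar's readings at 10.0 min and 30.0 min, 0.0105 /min as a fraction of the charge, and find that one turn of the catalyst charge takes 9.52 min at that pace, shorter than the 40 min asked. On the top rung, as an estimate that counts one partner per target at that pace and nothing else taking partner, autumn's charge of partner reckons out at 76.2 min, longer than the window, and summer's at 38.1 min. Expect, by this reckoning of mine, autumn to end no lower in target than summer, with more partner charged, and expect starting material in both flasks to read the charge less target less a gap of h catalyst charges.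

The forecast says autumn, with 18% (12% to 28%) for summer and 32% (25% to 39%) for autumn, holding that “Autumn should win unless the reaction is zero order in partner.” Its autumn number is what first order to completion through cedar's last reading gives.

The flasks give autumn as winner, 15.7% in summer and 25.0% in autumn, so the forecast's autumn number stands 7 points too high.

    starting material + free catalyst → catalyst intermediate A (k = 0.00580 /M/s, Ea = 85.0 kJ/mol)
    partner + catalyst intermediate A ⇌ catalyst intermediate B (K = 1.20 /M, k = 0.00780 /M/s, Ea = 88.0 kJ/mol, ΔH = −5.00 kJ/mol)
    catalyst intermediate B → by-product + catalyst intermediate C (k = 0.900 /s, Ea = 101 kJ/mol)
    catalyst intermediate C → free catalyst + target (k = 0.00380 /s, Ea = 107 kJ/mol)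
    partner → decomposed reagent (k = 0.00120 /s, Ea = 109 kJ/mol)
    (constants at 90 °C)

In autumn at 40.0 min, partner stands at 0.670% of its charge beside 1.08 M of decomposed reagent, and h comes to 0.970, with catalyst intermediate A, the resting state, holding 92.5% of the catalyst and catalyst intermediate C holding 4.47%. Reckon h on the neighbour, autumn with 25 mol% of free catalyst: its 42.4% of target and 33% of starting material give 0.985, and at 40.0 min its catalyst intermediate C stands at 0.477% and its catalyst intermediate A at 98.0% of the catalyst.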